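The number to carry through this flask is 22.0 kJ mol⁻¹, by which the activation energy of the right-handed coupling exceeds that of the left-handed one.

    partner + left-handed substrate → left-handed product (k1 = 22 M⁻¹ h⁻¹, Ea1 = 47.0 kJ mol⁻¹)
    partner + right-handed substrate → right-handed product (k2 = 5.7 M⁻¹ h⁻¹, Ea2 = 69.0 kJ mol⁻¹)
    left-handed substrate ⇌ right-handed substrate (k3 = 0.36 h⁻¹, Ea3 = 102 kJ mol⁻¹)
    2 partner → self-condensation product (k4 = 180 M⁻¹ h⁻¹, Ea4 = 46.0 kJ mol⁻¹)
    solid reagent ⇌ partner, rate k5*(cs5 - [partner]) while solid is left; crystals form when [partner] > cs5 (cs5 = 16 mM, k5 = 1.1 h⁻¹)
    partner → decomposition product (k6 = 1.8 × 10⁻⁴ h⁻¹, Ea6 = 113 kJ mol⁻¹)
    (constants at 25 °C)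

in all of them: left-handed substrate 0.020 M; solid reagent 0.0500 M; right-handed substrate 0.020 M; time 2.0 h
- midnight: temperature 55 °C
- dusk: temperature 40 °C
- summer: temperature 10 °C
- winter: temperature 25 °C

- partner is single-handed; left-handed substrate and right-handed substrate are mirror images of each other, charged as a racemate, each of them at the stated concentration
- a doubled species enters its step squared and goes two at a time
- as a solid, counted per litre of solution: solid reagent
- the list of constants is for 25 °C, to be carried to other temperatures by the activation energies
- at the start none of the solid reagent is in solution
- the handed part of partner does not stay in what it makes, so the products of the two hands are mirror images too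

- which flask leads in share of left-handed product in all that became left-handed product or right-handed product ("all alike" within 1.5 percentage points) (midnight / dusk / summer / winter / all alike)
- share of left-handed product in all that became left-handed product or right-handed product, midnight
- share of left-handed product in all that became left-handed product or right-handed product, dusk
- share of left-handed product in all that became left-handed product or right-handed product, summer
- share of left-handed product in all that became left-handed product or right-handed product, winter

Look at the two product peaks first. Left-handed product grows as k1 times partner times left-handed substrate, and right-handed product as k2 times partner times right-handed substrate. Partner therefore divides out of their ratio, and while the substrate stays racemic that ratio is k1/k2. In summer the gap makes it 6.18, and this selectivity factor, the left-handed over the right-handed coupling constant at the flask's temperature, gives a share of 86.1%. The same reckoning gives 79.4% for winter, 71.6% for dusk and 63.2% for midnight.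

But you should object that the faster hand is drawn down, so the substrate does not stay racemic. Treat this as a small correction to the large share. The logarithm of the ratio of left-handed to right-handed substrate falls at (k1 − k2) times partner, racemisation pulls it back, and the share shifts by share × (1 − share) × that logarithm averaged over the run.

This needs partner, which I take where dissolving balances self-condensation and both couplings. With summer's coupling constants of 8.06 M⁻¹ h⁻¹ and 1.30 M⁻¹ h⁻¹, that gives 7.61 mM. Summer's relaxation half-life of 8.51 h is longer than the run of 2.0 h, so little is pulled back, and the correction is 0.58 percentage points, leaving 85.5%. Winter, with partner at 5.06 mM, loses 0.88 points and stands at 78.5%.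

At dusk the relaxation half-life is 0.134 h, shorter than the run, which shrinks the correction but does not remove it: with partner at 3.23 mM, dusk loses 0.38 points and stands at 71.2%. Midnight's half-life of 0.0224 h is shorter still, and with partner at 1.97 mM that flask loses 0.076 points and stands at 63.1%. A last doubt is that partner starts from nothing, which makes my corrections slightly too large. Even so, summer stays ahead of winter by more than the margin, and I commit to summer.

The forecast names summer, with 63.1% for midnight, 71.3% for dusk, 85.6% for summer and 78.6% for winter, and says “the coldest flask clearly leads”.

The simulation puts summer first, with 63.1% for midnight, 71.2% for dusk, 85.6% for summer and 78.6% for winter. Summer's selectivity factor stands 0.49 points above that flask's reading. Against the run of 2.0 h, summer's relaxation half-life of 8.51 h is the longer, and at the end 91% of the left-handed and 98% of the right-handed substrate charge remain. Carried to the same flask at −15 °C, the factor becomes 15.3, a share of 93.9%, and that flask reads 93.8%.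

The constants used here were set for the occasion; no experiment stands behind them.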